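**Plan**

1. Retrosynthesis (labdane numbering: ring A = C1–C5, C10; ring B = C5–C10; C17 = exocyclic CH2 on C8; C11 = carbinol on C9; C12–C16 = butenolide arm; C18/C19 on C4; C20 on C10): cut C13=C14 of the butenolide (ring-closing metathesis) and C11–C12 (allylation of a C11 aldehyde), then C8=C17, then C4–C5 and C9–C10 together, then C6–C7 (dianion alkylation) and C3=C4 (Z-olefination).
2. Enabling feature: rings A and B form a trans-decalin whose equatorial C3–OH, quaternary C4 (axial C19H2O, equatorial C18H3), angular C20 on C10 and equatorial C9 substituent are what a chair–chair folded (E)-C5=C10 alkene gives when it opens a C3–C4 epoxide and is trapped at C10 by the C9 enol carbon of a C8/C11 β-keto ester.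
3. Forward: the geraniol chain gains C4/C18/C19 by Z-selective olefination and C7–C9/C11 by acetoacetate dianion alkylation; rings A and B close together in one cationic step; C17 and then C12–C16 are added, and the butenolide ring closes last.
4. Stereochemistry: Sharpless epoxidation sets C3 and C4; the cyclization relays them to C5, C10 and C9 (E-alkene gives the trans fusion, the Z-derived epoxide gives axial C19); C11 is set by a reagent-controlled CBS reduction.

Key step: step 10

Assumption: the (11R) configuration written in the target SMILES is taken as the goal, and the facial bias of the hindered C11 aldehyde is treated as unpredictable, so C11 is set by oxidation and reagent-controlled reduction.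

Step 1
Reactants: 1 geraniol
Product: 2 geranyl 4-methoxybenzyl ether
Conditions: NaH, 4-methoxybenzyl chloride, n-Bu4NI (cat.), THF/DMF, 0 °C → rt
Reagents that add atoms: 4-methoxybenzyl chloride, COc1ccc(CCl)cc1
Why: Williamson etherification masks the primary allylic hydroxyl (the later C6 electrophile) as an ether that should survive hydride, base and epoxidation and can be removed oxidatively in step 7.

Step 2
Reactants: 2 geranyl 4-methoxybenzyl ether
Product: 4 (4E)-6-[(4-methoxybenzyl)oxy]-4-methylhex-4-enal, via terminal epoxide 3 (not isolated)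
Conditions: mCPBA, NaHCO3, CH2Cl2, 0 °C; then H5IO6, THF/H2O, 0 °C
Reagents that add atoms: mCPBA (3-chloroperoxybenzoic acid), OOC(=O)c1cccc(Cl)c1
Why: Prilezhaev epoxidation should pick the more electron-rich distal alkene over the one deactivated by the allylic ether oxygen, and periodic acid then cleaves the epoxide through its diol (glycol cleavage) to the aldehyde and acetone, so the racemic epoxide centre is lost.

Step 3
Reactants: 4 (4E)-6-[(4-methoxybenzyl)oxy]-4-methylhex-4-enal; 5 ethyl 2-[bis(2,2,2-trifluoroethoxy)phosphoryl]propanoate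
Product: 6 ethyl (2Z,6E)-8-[(4-methoxybenzyl)oxy]-2,6-dimethylocta-2,6-dienoate
Conditions: KN(SiMe3)2, 18-crown-6, THF, −78 °C
Reagents that add atoms: none
Why: Still–Gennari olefination, in which the electron-poor trifluoroethyl phosphonate eliminates rapidly from the kinetic adduct, should give the (Z)-trisubstituted enoate and so place the future C19 carbon cis to the chain.

Step 4
Reactants: 6 ethyl (2Z,6E)-8-[(4-methoxybenzyl)oxy]-2,6-dimethylocta-2,6-dienoate
Product: 7 (2Z,6E)-8-[(4-methoxybenzyl)oxy]-2,6-dimethylocta-2,6-dien-1-ol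
Conditions: i-Bu2AlH, CH2Cl2, −78 → 0 °C
Reagents that add atoms: none
Why: 1,2-hydride reduction of the enoate should give the allylic alcohol without touching the alkene geometry or the benzyl-type ether.

Step 5
Reactants: 7 (2Z,6E)-8-[(4-methoxybenzyl)oxy]-2,6-dimethylocta-2,6-dien-1-ol
Product: 8 [(2S,3R)-3-{(3E)-5-[(4-methoxybenzyl)oxy]-3-methylpent-3-en-1-yl}-2-methyloxiran-2-yl]methanol
Conditions: Ti(OiPr)4 (0.2 equiv), L-(+)-diethyl tartrate (0.25 equiv), t-BuOOH, 4 Å MS, CH2Cl2, −20 °C
Reagents that add atoms: tert-butyl hydroperoxide, CC(C)(C)OO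
Why: Sharpless asymmetric epoxidation engages only the free allylic alcohol, and the L-(+)-tartrate should deliver oxygen to the face that gives the (2S,3R)-epoxide (C3 R and C4 S in labdane numbering), the same facial sense as for nerol, while the alkene next to the ether is left alone.

Step 6
Reactants: 8 [(2S,3R)-3-{(3E)-5-[(4-methoxybenzyl)oxy]-3-methylpent-3-en-1-yl}-2-methyloxiran-2-yl]methanol
Product: 9 tert-butyl({(2S,3R)-3-[(3E)-5-[(4-methoxybenzyl)oxy]-3-methylpent-3-en-1-yl]-2-methyloxiran-2-yl}methoxy)diphenylsilane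
Conditions: TBDPSCl, imidazole, DMF, 0 °C → rt
Reagents that add atoms: tert-butyl(chloro)diphenylsilane, CC(C)(C)[Si](Cl)(c1ccccc1)c1ccccc1
Why: imidazole-promoted silylation of the primary alcohol should give a bulky, weakly coordinating ether that will neither bind the Lewis acid nor take part in the epoxide opening of step 10.

Step 7
Reactants: 9 tert-butyl({(2S,3R)-3-[(3E)-5-[(4-methoxybenzyl)oxy]-3-methylpent-3-en-1-yl]-2-methyloxiran-2-yl}methoxy)diphenylsilane
Product: 10 (2E)-5-[(2R,3S)-3-{[(tert-butyldiphenylsilyl)oxy]methyl}-3-methyloxiran-2-yl]-3-methylpent-2-en-1-ol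
Conditions: DDQ, CH2Cl2/pH 7 buffer, 0 °C
Reagents that add atoms: none
Why: oxidative cleavage of the 4-methoxybenzyl ether (hydride abstraction by DDQ, then hydrolysis of the oxocarbenium ion) should free the allylic alcohol under neutral conditions that spare the acid-sensitive epoxide and the silyl ether.

Step 8
Reactants: 10 (2E)-5-[(2R,3S)-3-{[(tert-butyldiphenylsilyl)oxy]methyl}-3-methyloxiran-2-yl]-3-methylpent-2-en-1-ol
Product: 12 {[(2S,3R)-3-[(3E)-5-bromo-3-methylpent-3-en-1-yl]-2-methyloxiran-2-yl]methoxy}(tert-butyl)diphenylsilane, via allylic mesylate 11 (not isolated)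
Conditions: MsCl, Et3N, THF, −40 °C; then LiBr, THF, 0 °C
Reagents that add atoms: lithium bromide, [Li+].[Br-]
Why: mesylation followed by SN2 displacement with bromide should give the allylic bromide without acid, so that the trisubstituted epoxide stays closed and the (E)-alkene is not scrambled.

Step 9
Reactants: 12 {[(2S,3R)-3-[(3E)-5-bromo-3-methylpent-3-en-1-yl]-2-methyloxiran-2-yl]methoxy}(tert-butyl)diphenylsilane; 13 methyl acetoacetate
Product: 15 methyl (6E,10R,11S)-12-[(tert-butyldiphenylsilyl)oxy]-10,11-epoxy-7,11-dimethyl-3-oxododec-6-enoate, via acetoacetate dianion 14 (not isolated)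
Conditions: 13 (3 equiv), NaH then n-BuLi, THF, 0 °C; then 12, 0 °C; aq. NH4Cl
Reagents that add atoms: none
Why: γ-alkylation of the acetoacetate dianion, whose terminal carbanion is the more basic and more nucleophilic site, should displace the allylic bromide by SN2 and leave the β-keto ester and the epoxide intact.

Step 10
Reactants: 15 methyl (6E,10R,11S)-12-[(tert-butyldiphenylsilyl)oxy]-10,11-epoxy-7,11-dimethyl-3-oxododec-6-enoate
Product: 16 methyl (1S,4aS,5R,6R,8aR)-5-{[(tert-butyldiphenylsilyl)oxy]methyl}-6-hydroxy-5,8a-dimethyl-2-oxodecahydronaphthalene-1-carboxylate (C8 ketone, equatorial C9 ester whose carbon is C11, equatorial C3–OH, axial C19H2OSi, trans fusion with axial C20)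
Conditions: MeAlCl2 (2.5 equiv), CH2Cl2 (high dilution), −78 °C; aq. potassium sodium tartrate
Reagents that add atoms: none
Why: MeAlCl2 (one equivalent is held by the β-keto ester as its aluminium enolate) binds the epoxide oxygen, the C5=C10 alkene attacks C4 anti to the breaking C4–O bond, and the tertiary C10 cation that develops is taken by the enol carbon C9, so that C4–C5 and C9–C10 form in one cationic cascade and work-up returns the β-keto ester and the C3 alcohol; the closest known reaction type is the Lewis-acid-promoted epoxy-polyene cyclization terminated by a β-dicarbonyl enol. Ring A closes by 6-endo opening of the epoxide (both epoxide carbons and both alkene carbons lie in the new ring) and ring B by 6-endo attack of the enol carbon on C10, each through a chair. C3 keeps the configuration from step 5 and its oxygen becomes equatorial, C4 is inverted so that the silyloxymethyl group that was cis to the chain on the epoxide becomes axial, C5 and C10 arise by anti addition across the (E)-alkene and give the trans ring fusion with C20 axial, and C9 forms with (or equilibrates through the enol to) the equatorial ester. The step needs termination at carbon instead of at the enol oxygen, closure of both rings before proton loss, and no 1,2-shift of the opened epoxide. The single epoxide enantiomer with the chair–chair fold fixes the absolute sense, the (E)-alkene and the (Z)-derived epoxide fix the relative configuration, and the bulky non-coordinating silyl ether keeps the C19 oxygen out of the ionization.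

Step 11
Reactants: 16 bicyclic β-keto ester
Product: 17 C3 tert-butyldimethylsilyl ether of 16
Conditions: TBSOTf, 2,6-lutidine, CH2Cl2, −78 → 0 °C
Reagents that add atoms: tert-butyldimethylsilyl trifluoromethanesulfonate, CC(C)(C)[Si](C)(C)OS(=O)(=O)C(F)(F)F
Why: silyl triflate silylation should cap the hindered equatorial C3 alcohol ahead of the two later oxidations, and any enol silyl ether of the β-keto ester is expected to hydrolyse on aqueous work-up.

Step 12
Reactants: 17 C3 tert-butyldimethylsilyl ether of 16
Product: 18 methyl ester with exocyclic C8=C17 alkene (C8=O of 17 replaced by C8=CH2; C9 ester equatorial)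
Conditions: Zn, CH2Br2, TiCl4, THF, 0 °C; then 17, CH2Cl2, rt
Reagents that add atoms: dibromomethane, BrCBr
Why: Lombardo methylenation with the non-basic zinc–titanium methylene reagent should convert the C8 ketone into the exocyclic alkene without epimerising C9, whose ester stays equatorial.

Step 13
Reactants: 18 methyl ester with exocyclic C8=C17 alkene
Product: 19 C11 primary alcohol (CO2Me of 18 reduced to CH2OH)
Conditions: i-Bu2AlH, CH2Cl2, −78 → 0 °C
Reagents that add atoms: none
Why: hydride reduction of the hindered methyl ester should give the primary C11 alcohol and leave both silyl ethers and the exocyclic alkene untouched.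

Step 14
Reactants: 19 C11 primary alcohol
Product: 20 C11 aldehyde (equatorial C9–CHO, β,γ to C8=C17)
Conditions: Dess–Martin periodinane, NaHCO3, CH2Cl2, 0 °C → rt
Reagents that add atoms: none
Why: Dess–Martin oxidation under buffered, non-basic conditions should stop at the β,γ-unsaturated aldehyde without moving the C8=C17 alkene into conjugation or epimerising C9.

Step 15
Reactants: 21 2-(bromomethyl)acrylic acid; 22 allyl alcohol
Product: 23 allyl 2-(bromomethyl)acrylate
Conditions: TsOH·H2O (cat.), BHT (cat.), benzene, reflux, Dean–Stark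
Reagents that add atoms: none
Why: Fischer esterification with azeotropic removal of water should give a reagent that carries both the allylic bromide for C11–C12 bond formation and the allyl ester for the later ring closure.

Step 16
Reactants: 20 C11 aldehyde; 23 allyl 2-(bromomethyl)acrylate
Product: 24 C11 carbinol carrying C12H2–C13(=CH2)–CO2CH2CH=CH2 (both C11 epimers)
Conditions: In powder, THF/H2O (1:1), rt
Reagents that add atoms: none
Why: indium-mediated Barbier allylation should add the 2-(alkoxycarbonyl)allyl unit to the hindered aldehyde under neutral aqueous conditions that tolerate the silyl ethers and do not epimerise C9, and no control of the new C11 centre is needed because it is reset in steps 18 and 19.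

Step 17
Reactants: 24 C11 carbinol with allyl acrylate arm
Product: 25 α-substituted butenolide with C11–OH (both C11 epimers)
Conditions: second-generation Grubbs catalyst (C46H65Cl2N2PRu, 10 mol%), CH2Cl2, 40 °C
Reagents that add atoms: none
Why: ring-closing metathesis of the allyl 2-substituted acrylate should close the butenolide ring (C13=C14) with loss of ethylene, the hindered exocyclic C8=C17 alkene being too slow a partner to interfere.

Step 18
Reactants: 25 α-substituted butenolide with C11–OH
Product: 26 C11 ketone (3-O-TBS-19-O-TBDPS-14-deoxy-11-oxoandrographolide)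
Conditions: Dess–Martin periodinane, NaHCO3, CH2Cl2, 0 °C → rt
Reagents that add atoms: none
Why: Dess–Martin oxidation should converge both C11 epimers on one ketone under buffered conditions mild enough to keep the C8=C17 and C13=C14 alkenes out of conjugation with the new carbonyl group.

Step 19
Reactants: 26 C11 ketone
Product: 27 (11R)-alcohol (3-O-TBS-19-O-TBDPS-14-deoxy-11-hydroxyandrographolide)
Conditions: (S)-Me-CBS (1.0 equiv), catecholborane, toluene, −78 → −40 °C
Reagents that add atoms: none
Why: Corey–Bakshi–Shibata reduction, in which the (S)-oxazaborolidine binds the ketone anti to the bulky C9 flank and delivers hydride in the sense that turns acetophenone into (R)-1-phenylethanol, should give the (11R)-carbinol, with catecholborane chosen because it does not hydroborate the alkenes or reduce the lactone at low temperature.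

Step 20
Reactants: 27 (11R)-alcohol
Product: 28 14-deoxy-11-hydroxyandrographolide
Conditions: HF·pyridine, pyridine, THF, 0 °C → rt
Reagents that add atoms: none
Why: fluoride-driven cleavage of both silyl ethers under buffered conditions should free the C3 and C19 hydroxyls without translactonisation of the butenolide or migration of the exocyclic alkene.

**Compound list**

1 | geraniol, (2E)-3,7-dimethylocta-2,6-dien-1-ol | CC(C)=CCC/C(C)=C/CO | starting material
2 | geranyl 4-methoxybenzyl ether | CC(C)=CCC/C(C)=C/COCc1ccc(OC)cc1 | intermediate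
3 | terminal epoxide, racemic 2,2-dimethyl-3-{(3E)-5-[(4-methoxybenzyl)oxy]-3-methylpent-3-en-1-yl}oxirane | CC1(C)OC1CC/C(C)=C/COCc1ccc(OC)cc1 | intermediate
4 | (4E)-6-[(4-methoxybenzyl)oxy]-4-methylhex-4-enal | O=CCC/C(C)=C/COCc1ccc(OC)cc1 | intermediate
5 | ethyl 2-[bis(2,2,2-trifluoroethoxy)phosphoryl]propanoate | CCOC(=O)C(C)P(=O)(OCC(F)(F)F)OCC(F)(F)F | starting material
6 | ethyl (2Z,6E)-8-[(4-methoxybenzyl)oxy]-2,6-dimethylocta-2,6-dienoate | CCOC(=O)/C(C)=C\CC/C(C)=C/COCc1ccc(OC)cc1 | intermediate
7 | (2Z,6E)-8-[(4-methoxybenzyl)oxy]-2,6-dimethylocta-2,6-dien-1-ol | OC/C(C)=C\CC/C(C)=C/COCc1ccc(OC)cc1 | intermediate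
8 | [(2S,3R)-3-{(3E)-5-[(4-methoxybenzyl)oxy]-3-methylpent-3-en-1-yl}-2-methyloxiran-2-yl]methanol | COc1ccc(COC/C=C(\C)CC[C@H]2O[C@@]2(C)CO)cc1 | intermediate
9 | tert-butyl({(2S,3R)-3-[(3E)-5-[(4-methoxybenzyl)oxy]-3-methylpent-3-en-1-yl]-2-methyloxiran-2-yl}methoxy)diphenylsilane | COc1ccc(COC/C=C(\C)CC[C@H]2O[C@@]2(C)CO[Si](c3ccccc3)(c4ccccc4)C(C)(C)C)cc1 | intermediate
10 | (2E)-5-[(2R,3S)-3-{[(tert-butyldiphenylsilyl)oxy]methyl}-3-methyloxiran-2-yl]-3-methylpent-2-en-1-ol | OC/C=C(\C)CC[C@H]1O[C@@]1(C)CO[Si](c2ccccc2)(c3ccccc3)C(C)(C)C | intermediate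
11 | allylic mesylate, methanesulfonate of 10 | CS(=O)(=O)OC/C=C(\C)CC[C@H]1O[C@@]1(C)CO[Si](c2ccccc2)(c3ccccc3)C(C)(C)C | intermediate
12 | {[(2S,3R)-3-[(3E)-5-bromo-3-methylpent-3-en-1-yl]-2-methyloxiran-2-yl]methoxy}(tert-butyl)diphenylsilane | BrC/C=C(\C)CC[C@H]1O[C@@]1(C)CO[Si](c2ccccc2)(c3ccccc3)C(C)(C)C | intermediate
13 | methyl acetoacetate | COC(=O)CC(C)=O | starting material
14 | acetoacetate dianion (sodium lithium salt of methyl acetoacetate) | C=C([O-])C=C([O-])OC.[Li+].[Na+] | intermediate
15 | methyl (6E,10R,11S)-12-[(tert-butyldiphenylsilyl)oxy]-10,11-epoxy-7,11-dimethyl-3-oxododec-6-enoate | COC(=O)CC(=O)CC/C=C(\C)CC[C@H]1O[C@@]1(C)CO[Si](c2ccccc2)(c3ccccc3)C(C)(C)C | intermediate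
16 | methyl (1S,4aS,5R,6R,8aR)-5-{[(tert-butyldiphenylsilyl)oxy]methyl}-6-hydroxy-5,8a-dimethyl-2-oxodecahydronaphthalene-1-carboxylate | O=C1CC[C@@H]2[C@](C)(CO[Si](c3ccccc3)(c4ccccc4)C(C)(C)C)[C@H](O)CC[C@@]2(C)[C@@H]1C(=O)OC | intermediate
17 | C3 tert-butyldimethylsilyl ether of 16 (same ring configuration) | O=C1CC[C@@H]2[C@](C)(CO[Si](c3ccccc3)(c4ccccc4)C(C)(C)C)[C@H](O[Si](C)(C)C(C)(C)C)CC[C@@]2(C)[C@@H]1C(=O)OC | intermediate
18 | methyl ester with exocyclic C8=C17 alkene, C3–OTBS, C19–OTBDPS, equatorial C9–CO2Me | C=C1CC[C@@H]2[C@](C)(CO[Si](c3ccccc3)(c4ccccc4)C(C)(C)C)[C@H](O[Si](C)(C)C(C)(C)C)CC[C@@]2(C)[C@@H]1C(=O)OC | intermediate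
19 | C11 primary alcohol (C9–CH2OH) of the 8(17)-ene | C=C1CC[C@@H]2[C@](C)(CO[Si](c3ccccc3)(c4ccccc4)C(C)(C)C)[C@H](O[Si](C)(C)C(C)(C)C)CC[C@@]2(C)[C@@H]1CO | intermediate
20 | C11 aldehyde (C9–CHO) of the 8(17)-ene | C=C1CC[C@@H]2[C@](C)(CO[Si](c3ccccc3)(c4ccccc4)C(C)(C)C)[C@H](O[Si](C)(C)C(C)(C)C)CC[C@@]2(C)[C@@H]1C=O | intermediate
21 | 2-(bromomethyl)acrylic acid | OC(=O)C(=C)CBr | starting material
22 | allyl alcohol | OCC=C | starting material
23 | allyl 2-(bromomethyl)acrylate | C=CCOC(=O)C(=C)CBr | intermediate
24 | allyl 2-methylidene-4-hydroxybutanoate arm on C9 (C11–OH, both C11 epimers) | C=C1CC[C@@H]2[C@](C)(CO[Si](c3ccccc3)(c4ccccc4)C(C)(C)C)[C@H](O[Si](C)(C)C(C)(C)C)CC[C@@]2(C)[C@@H]1C(O)CC(=C)C(=O)OCC=C | intermediate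
25 | 3-O-TBS-19-O-TBDPS-14-deoxy-11-hydroxyandrographolide as both C11 epimers | C=C1CC[C@@H]2[C@](C)(CO[Si](c3ccccc3)(c4ccccc4)C(C)(C)C)[C@H](O[Si](C)(C)C(C)(C)C)CC[C@@]2(C)[C@@H]1C(O)CC1=CCOC1=O | intermediate
26 | 3-O-TBS-19-O-TBDPS-14-deoxy-11-oxoandrographolide | C=C1CC[C@@H]2[C@](C)(CO[Si](c3ccccc3)(c4ccccc4)C(C)(C)C)[C@H](O[Si](C)(C)C(C)(C)C)CC[C@@]2(C)[C@@H]1C(=O)CC1=CCOC1=O | intermediate
27 | (11R)-3-O-TBS-19-O-TBDPS-14-deoxy-11-hydroxyandrographolide | C=C1CC[C@@H]2[C@](C)(CO[Si](c3ccccc3)(c4ccccc4)C(C)(C)C)[C@H](O[Si](C)(C)C(C)(C)C)CC[C@@]2(C)[C@@H]1[C@H](O)CC1=CCOC1=O | intermediate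
28 | 14-deoxy-11-hydroxyandrographolide, 3-{(2R)-2-hydroxy-2-[(1R,4aS,5R,6R,8aR)-6-hydroxy-5-(hydroxymethyl)-5,8a-dimethyl-2-methylidenedecahydronaphthalen-1-yl]ethyl}furan-2(5H)-one | C=C1CC[C@@H]2[C@](C)(CO)[C@H](O)CC[C@@]2(C)[C@@H]1[C@H](O)CC1=CCOC1=O | target

**Step count and risks**

Total steps: 20 (19 on the main line plus step 15 for reagent 23). Longest linear sequence: 19 steps (steps 1–14 and 16–20, from geraniol).

Most likely to fail, in this order:

Step 10. The enol may terminate through oxygen to give a cyclic enol ether, the cascade may stop after ring A by proton loss, or the opened epoxide may rearrange to a ketone before the alkene attacks. The fallback changes the terminating group and sets out from 15. NaH and PhNTf2 (THF, 0 °C) should convert the chelated sodium enolate into the (Z)-enol triflate F1. Coupling with Me3SiCH2MgCl under Pd(PPh3)4 catalysis (Et2O, 0 °C, Kumada coupling) should give the (Z)-2-(trimethylsilylmethyl)enoate, allylsilane F2. MeAlCl2 (CH2Cl2, −78 °C) then triggers the same epoxide-initiated closure of rings A and B, but C9 now attacks C10 as the γ-carbon of an allylsilane, which can only terminate through carbon and releases the C8=C17 alkene directly, giving the hydroxy ester F3. Silylation as in step 11 comes back to the route at 18, so step 12 is bypassed as well.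

Step 19. Hydride delivery to the hindered C11 ketone may show poor facial selectivity if the substrate bias opposes the reagent, and the doubly activated C9–H and C12–H2 positions may enolise and let the alkenes migrate. The fallback sets C11 during C–C bond formation and sets out from aldehyde 20. Allenylboronic acid pinacol ester with the chiral phosphoric acid (R)-TRIP (toluene, 4 Å MS, 0 °C), the enantiomer expected to direct attack to the Re face, should give the (11R)-homopropargylic alcohol F4. Double deprotonation (n-BuLi, THF, −78 °C) and paraformaldehyde should give the propargylic diol F5. Hydroxyl-directed trans-hydroalumination with NaAlH2(OCH2CH2OMe)2 (THF, 0 °C) and iodination at −78 °C should give the (Z)-3-iodoallylic alcohol F6. Carbonylative lactonisation (PdCl2(PPh3)2, CO 1 atm, K2CO3, THF, 50 °C) closes the butenolide and comes back to the route at 27, steps 15–19 being bypassed.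

Step 12. The titanium reagent may enolise or chelate the β-keto ester, so that methylene transfer to the hindered C8 carbonyl stalls or C9 epimerises. The fallback introduces C17 by cross-coupling and sets out from 17. NaH and PhNTf2 should give the C8 enol triflate F7. Coupling with Me3SiCH2MgCl under Pd(PPh3)4 catalysis should give the vinylogous α-silyl ester F8. Fluoride (CsF, MeOH/THF, 0 °C) cleaves the C–Si bond, and the dienolate should be protonated at C9 from the face opposite C20, which moves the double bond to C8=C17 and comes back to the route at 18.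

Further compounds
F1 | step 10 | methyl (2Z,6E,10R,11S)-12-[(tert-butyldiphenylsilyl)oxy]-10,11-epoxy-7,11-dimethyl-3-{[(trifluoromethyl)sulfonyl]oxy}dodeca-2,6-dienoate | COC(=O)/C=C(\OS(=O)(=O)C(F)(F)F)CC/C=C(\C)CC[C@H]1O[C@@]1(C)CO[Si](c2ccccc2)(c3ccccc3)C(C)(C)C
F2 | step 10 | methyl (2Z,6E,10R,11S)-12-[(tert-butyldiphenylsilyl)oxy]-10,11-epoxy-7,11-dimethyl-3-[(trimethylsilyl)methyl]dodeca-2,6-dienoate | COC(=O)/C=C(\C[Si](C)(C)C)CC/C=C(\C)CC[C@H]1O[C@@]1(C)CO[Si](c2ccccc2)(c3ccccc3)C(C)(C)C
F3 | step 10 | methyl ester with exocyclic C8=C17 alkene and free C3–OH (18 without the TBS group) | C=C1CC[C@@H]2[C@](C)(CO[Si](c3ccccc3)(c4ccccc4)C(C)(C)C)[C@H](O)CC[C@@]2(C)[C@@H]1C(=O)OC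
F4 | step 19 | (11R)-homopropargylic alcohol (C9–CH(OH)–CH2–C≡CH) | C=C1CC[C@@H]2[C@](C)(CO[Si](c3ccccc3)(c4ccccc4)C(C)(C)C)[C@H](O[Si](C)(C)C(C)(C)C)CC[C@@]2(C)[C@@H]1[C@H](O)CC#C
F5 | step 19 | (11R)-propargylic diol (C9–CH(OH)–CH2–C≡C–CH2OH) | C=C1CC[C@@H]2[C@](C)(CO[Si](c3ccccc3)(c4ccccc4)C(C)(C)C)[C@H](O[Si](C)(C)C(C)(C)C)CC[C@@]2(C)[C@@H]1[C@H](O)CC#CCO
F6 | step 19 | (11R,13Z)-3-iodoallylic alcohol (C9–CH(OH)–CH2–C(I)=CH–CH2OH) | C=C1CC[C@@H]2[C@](C)(CO[Si](c3ccccc3)(c4ccccc4)C(C)(C)C)[C@H](O[Si](C)(C)C(C)(C)C)CC[C@@]2(C)[C@@H]1[C@H](O)C/C(I)=C/CO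
F7 | step 12 | C8 enol triflate of 17 (C8=C9, methyl ester on C9) | COC(=O)C1=C(OS(=O)(=O)C(F)(F)F)CC[C@@H]2[C@](C)(CO[Si](c3ccccc3)(c4ccccc4)C(C)(C)C)[C@H](O[Si](C)(C)C(C)(C)C)CC[C@@]12C
F8 | step 12 | C8-(trimethylsilylmethyl) C8=C9 unsaturated methyl ester | COC(=O)C1=C(C[Si](C)(C)C)CC[C@@H]2[C@](C)(CO[Si](c3ccccc3)(c4ccccc4)C(C)(C)C)[C@H](O[Si](C)(C)C(C)(C)C)CC[C@@]12C
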